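**Retrosynthetic overview**

The target is a hexasubstituted benzoate. Ring A (C1 CO2Me, C2 OH, C3 prenyl, C4 OH, C5 prenyl, C6 4-hydroxyphenethyl) is read as the dehydro form of a cyclohexane-1,3-dione whose C3–C4–C5 unit, with both prenyl groups, is a symmetrical dialkyl ketone.
Last disconnections: removal of an O-allyl group from the remote phenol and loss of H2 across C5–C6 lead back to a 2,4-dioxocyclohexane-1-carboxylate.
Key disconnection: C5–C6 (Michael) and C2–C3 (Claisen) split ring A into 2,10-dimethylundeca-2,9-dien-6-one and an alkylidene malonate that carries C1, C2, C6 and the arylethyl chain.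
The ketone comes from dimethyl 3-oxopentanedioate and prenyl bromide; the alkylidene malonate comes from methyl 3-(4-hydroxyphenyl)propanoate by allylation, partial reduction and Knoevenagel condensation.
Ring order: the hydroxyphenyl ring is bought; ring A is the only ring made, in the key step, and is aromatised afterwards.

Key step: step 6

Remark: the remote phenol is carried as an allyl ether, because the ring closure is finished under methoxide in methanol, which an aryl silyl ether would not be expected to survive.
Remark: the target has no stereocentre; the annulation product is a keto–enol tautomer mixture and is drawn as the racemic 5,6-trans dienol.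

**Route**

Step 1
Reactants: 1 dimethyl 3-oxopentanedioate (dimethyl 1,3-acetonedicarboxylate); 2 prenyl bromide (1-bromo-3-methylbut-2-ene, 2.1 equiv)
Product: 3 dimethyl 2,4-bis(3-methylbut-2-enyl)-3-oxopentanedioate (dl/meso mixture)
Conditions: K2CO3, acetone, reflux
Reagents that add atoms: none
Why: Double C-alkylation of a β-keto ester, in which the untouched C4 methylene of the mono-prenylated intermediate is the more acidic and less hindered site, so the second prenyl group should enter there and give the symmetrical 2,4-pattern (both diastereomers converge in step 2).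

Step 2
Reactants: 3 dimethyl 2,4-bis(3-methylbut-2-enyl)-3-oxopentanedioate
Product: 5 2,10-dimethylundeca-2,9-dien-6-one, via oxoglutaric diacid 4 (not isolated)
Conditions: NaOH, MeOH/H2O, rt; then aq. HCl to pH 2, 50 °C
Reagents that add atoms: none
Why: Ester saponification followed by decarboxylation of the β-keto diacid (ketonic hydrolysis) leaves only the symmetrical ketone, and the dilute acid and mild warming should spare the trisubstituted alkenes.

Step 3
Reactants: 6 methyl 3-(4-hydroxyphenyl)propanoate
Product: 7 methyl 3-[4-(allyloxy)phenyl]propanoate
Conditions: allyl bromide, K2CO3, acetone, reflux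
Reagents that add atoms: allyl bromide, C=CCBr
Why: Williamson ether synthesis on the phenoxide gives an ether that is inert to hydride, amide base and methoxide and can later be removed without acid or fluoride.

Step 4
Reactants: 7 methyl 3-[4-(allyloxy)phenyl]propanoate
Product: 9 3-[4-(allyloxy)phenyl]propanal, via aluminium hemiacetal 8 (not isolated)
Conditions: i-Bu2AlH (1.1 equiv), CH2Cl2, −78 °C; then MeOH, aq. potassium sodium tartrate
Reagents that add atoms: none
Why: Partial reduction of an unhindered methyl ester with i-Bu2AlH, in which the tetrahedral aluminium hemiacetal is stable at −78 °C and releases the aldehyde only on hydrolytic work-up.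

Step 5
Reactants: 9 3-[4-(allyloxy)phenyl]propanal; 10 dimethyl malonate
Product: 11 dimethyl 2-{3-[4-(allyloxy)phenyl]propylidene}malonate
Conditions: piperidine (cat.), AcOH (cat.), benzene, reflux, Dean–Stark
Reagents that add atoms: none
Why: Knoevenagel condensation driven by azeotropic removal of water; the two ester groups are identical, so no alkene geometry has to be controlled.

Step 6
Reactants: 5 2,10-dimethylundeca-2,9-dien-6-one; 11 dimethyl 2-{3-[4-(allyloxy)phenyl]propylidene}malonate
Product: 13 methyl 6-{2-[4-(allyloxy)phenyl]ethyl}-3,5-bis(3-methylbut-2-enyl)-2,4-dioxocyclohexane-1-carboxylate (racemic 5,6-trans; drawn as the dienol tautomer), via Michael adduct 12 (not isolated)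
Conditions: LiN(i-Pr)2 (LDA, 1.0 equiv), THF, −78 °C, 5; then 11, −78 °C; then NaOMe, MeOH, −78 → 65 °C; aq. HCl work-up at 0 °C
Reagents that add atoms: none
Why: The preformed lithium enolate of symmetrical ketone 5 adds to the β-carbon of the doubly activated acceptor 11 (Michael addition, bond C5–C6) to give the malonate anion of 12; methoxide in methanol then equilibrates this with the C3 enolate, which attacks one malonate ester and expels methoxide (intramolecular Claisen condensation, bond C2–C3), and deprotonation of the acidic β-tricarbonyl product pulls all equilibria forward. The closest known reaction type is the consecutive Michael–Claisen synthesis of cyclohexane-1,3-diones from ketones and unsaturated esters, of which the alkoxide closure of a δ-keto malonate in the dimedone synthesis is the classical case. Ring A closes in a 6-(enolendo)-exo-trig mode, because both carbons of the attacking enolate (C3 and C4) lie inside the new ring, and this mode is favoured for six-membered rings. The sp3 centres at C5 and C6 need no control; under the equilibrating methoxide conditions the 5,6-trans isomer should prevail, and both centres are erased in step 7. The selectivity needed is conjugate addition over removal of a γ-proton from 11, which the low temperature, the lithium counter-ion and the high electrophilicity of the alkylidene malonate should secure; the symmetry of 5 removes any regiochemical question, and only C3 can reach an ester carbonyl through a six-membered transition state.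

Step 7
Reactants: 13 methyl 6-{2-[4-(allyloxy)phenyl]ethyl}-3,5-bis(3-methylbut-2-enyl)-2,4-dioxocyclohexane-1-carboxylate
Product: 14 methyl 6-{2-[4-(allyloxy)phenyl]ethyl}-2,4-dihydroxy-3,5-bis(3-methylbut-2-enyl)benzoate
Conditions: DDQ (1.05 equiv), 1,4-dioxane, rt
Reagents that add atoms: none
Why: Dehydrogenative aromatisation with DDQ, in which hydride abstraction from C6 of the dienol gives a cation stabilised by both enol oxygens (the σ-complex of the resorcinol) and loss of the C5 proton gives the arene; one equivalent at room temperature should leave the prenyl groups untouched.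

Step 8
Reactants: 14 methyl 6-{2-[4-(allyloxy)phenyl]ethyl}-2,4-dihydroxy-3,5-bis(3-methylbut-2-enyl)benzoate
Product: 15 methyl 2,4-dihydroxy-6-[2-(4-hydroxyphenyl)ethyl]-3,5-bis(3-methylbut-2-enyl)benzoate (target)
Conditions: Pd(PPh3)4 (5 mol %), morpholine, THF, rt
Reagents that add atoms: none
Why: Tsuji–Trost deallylation, in which zerovalent palladium ionises the aryl allyl ether to a π-allyl complex and the phenoxide while morpholine traps the allyl group; the C-prenyl groups carry no leaving group and the conditions are neither acidic nor oxidising.

**Compound list**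

1 | dimethyl 3-oxopentanedioate | COC(=O)CC(=O)CC(=O)OC | starting material
2 | prenyl bromide (1-bromo-3-methylbut-2-ene) | CC(C)=CCBr | starting material
3 | dimethyl 2,4-bis(3-methylbut-2-enyl)-3-oxopentanedioate (dl/meso mixture) | COC(=O)C(CC=C(C)C)C(=O)C(CC=C(C)C)C(=O)OC | intermediate
4 | 2,4-bis(3-methylbut-2-enyl)-3-oxopentanedioic acid (not isolated) | OC(=O)C(CC=C(C)C)C(=O)C(CC=C(C)C)C(O)=O | intermediate
5 | 2,10-dimethylundeca-2,9-dien-6-one | CC(C)=CCCC(=O)CCC=C(C)C | intermediate
6 | methyl 3-(4-hydroxyphenyl)propanoate | COC(=O)CCc1ccc(O)cc1 | starting material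
7 | methyl 3-[4-(allyloxy)phenyl]propanoate | COC(=O)CCc1ccc(OCC=C)cc1 | intermediate
8 | {3-[4-(allyloxy)phenyl]-1-methoxypropoxy}diisobutylaluminium (not isolated) | COC(CCc1ccc(OCC=C)cc1)O[Al](CC(C)C)CC(C)C | intermediate
9 | 3-[4-(allyloxy)phenyl]propanal | O=CCCc1ccc(OCC=C)cc1 | intermediate
10 | dimethyl malonate | COC(=O)CC(=O)OC | starting material
11 | dimethyl 2-{3-[4-(allyloxy)phenyl]propylidene}malonate | COC(=O)C(=CCCc1ccc(OCC=C)cc1)C(=O)OC | intermediate
12 | dimethyl 2-{1-[4-(allyloxy)phenyl]-9-methyl-4-(3-methylbut-2-enyl)-5-oxodec-8-en-3-yl}malonate (racemic diastereomer mixture, not isolated) | COC(=O)C(C(=O)OC)C(CCc1ccc(OCC=C)cc1)C(CC=C(C)C)C(=O)CCC=C(C)C | intermediate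
13 | methyl 6-{2-[4-(allyloxy)phenyl]ethyl}-3,5-bis(3-methylbut-2-enyl)-2,4-dioxocyclohexane-1-carboxylate (dienol tautomer, racemic, 5,6-trans, one enantiomer drawn) | COC(=O)C1=C(O)C(CC=C(C)C)=C(O)[C@@H](CC=C(C)C)[C@@H]1CCc1ccc(OCC=C)cc1 | intermediate
14 | methyl 6-{2-[4-(allyloxy)phenyl]ethyl}-2,4-dihydroxy-3,5-bis(3-methylbut-2-enyl)benzoate | COC(=O)c1c(O)c(CC=C(C)C)c(O)c(CC=C(C)C)c1CCc1ccc(OCC=C)cc1 | intermediate
15 | methyl 2,4-dihydroxy-6-[2-(4-hydroxyphenyl)ethyl]-3,5-bis(3-methylbut-2-enyl)benzoate | COC(=O)c1c(O)c(CC=C(C)C)c(O)c(CC=C(C)C)c1CCc1ccc(O)cc1 | target

**Step count**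

Total steps: 8. Longest linear sequence: 6 steps (steps 3, 4, 5, 6, 7, 8, from compound 6 to target 15).

**Steps most likely to fail**

Step 6 (key annulation). The lithium enolate may remove a γ-proton from the alkylidene malonate instead of adding to it, returning ketone and a deconjugated malonate, or the adduct may revert under methoxide before it closes. Fallback, setting out from ketone 5 and acceptor 11: the ketone is converted with LiN(i-Pr)2 and Me3SiCl in THF at −78 °C into the trimethylsilyl enol ether F1. F1 is then combined with 11 under TiCl4 in CH2Cl2 at −78 °C in a Mukaiyama–Michael addition. No base is present, so proton transfer from the γ-position cannot compete. Aqueous work-up should give the neutral Michael adduct 12, now isolated. The route is rejoined at 12, which is closed to 13 with NaOMe in MeOH at reflux as in the second stage of step 6.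

Step 7 (aromatisation). DDQ may go on to abstract benzylic hydride from the prenyl groups of the newly formed resorcinol (chromene formation), or the dehydrogenation may stall. Fallback, setting out from dione 13: double deprotonation with LiN(i-Pr)2 (2.2 equiv) in THF at −78 °C gives the dianion, whose last-formed and most reactive site is C1 (α to the ester). Quenching with PhSeBr at −78 °C, where enolate selenenylation is much faster than addition to alkenes, should give the C1 phenylselenide F2. Oxidation with H2O2 and pyridine in CH2Cl2 at 0 °C gives the selenoxide. Its only β-hydrogen is on C6, so syn-elimination gives the C1–C6 enedione, which tautomerises to arene 14, where the route is rejoined.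

Step 1 (bis-prenylation). The second alkylation may go in part to the already substituted carbon, to oxygen, or a third time, giving a mixture that is hard to separate. Fallback, setting out from prenyl bromide 2 and purchased 6-methylhept-5-en-2-one F3: condensation of F3 with 1,1-dimethylhydrazine gives the N,N-dimethylhydrazone F4. Deprotonation at the methyl group with LiN(i-Pr)2 in THF at 0 °C and alkylation with 2 gives the alkylated hydrazone F5. Hydrolysis with CuCl2 in THF and aqueous pH 7 phosphate buffer releases ketone 5, where the route is rejoined.

Further compounds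
F1 | step 6 | trimethyl[(2,10-dimethylundeca-2,5,9-trien-6-yl)oxy]silane (E/Z mixture) | CC(C)=CCC=C(O[Si](C)(C)C)CCC=C(C)C
F2 | step 7 | methyl 6-{2-[4-(allyloxy)phenyl]ethyl}-3,5-bis(3-methylbut-2-enyl)-2,4-dioxo-1-(phenylselanyl)cyclohexane-1-carboxylate (racemic) | COC(=O)C1([Se]c2ccccc2)C(=O)C(CC=C(C)C)C(=O)C(CC=C(C)C)C1CCc1ccc(OCC=C)cc1
F3 | step 1 | 6-methylhept-5-en-2-one | CC(=O)CCC=C(C)C
F4 | step 1 | 6-methylhept-5-en-2-one N,N-dimethylhydrazone | CC(CCC=C(C)C)=NN(C)C
F5 | step 1 | 2,10-dimethylundeca-2,9-dien-6-one N,N-dimethylhydrazone | CC(C)=CCCC(CCC=C(C)C)=NN(C)C
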